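The route rests on cutting the C4–C5 bond of ring A, the methylenecyclohexane ring (C1–C4, C5, C10) of the aryl-bearing decalin: C4 carries the exocyclic CH2 and C5 is the quaternary ring-fusion carbon. This vinyl-on-quaternary-carbon motif is exploited by placing a temporary ketone at C6 of ring B (C5–C10), so that C5 becomes an enolate carbon and C4 a 2-bromoalkene. One palladium-catalysed intramolecular α-alkenylation then closes ring A last, sets C5 cis to C10 from either C5 epimer and installs the methylene. Its precursor is a cyclohexanone (ring B, stereocentres from a Diels–Alder reaction) already carrying the arylmethyl group and the second decalin.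

Key step: step 18

Assumption: the target is drawn and delivered as the free bis(hydrogen sulfate) (formed as its pyridinium salt and protonated on an acid resin), and in the three catalyst-controlled steps (3, 5, 15) the ligand or catalyst antipode named is the one expected to give the drawn configuration.

Atom labels C1–C11 in the Why lines are those of the strategy paragraph (C11 = the exocyclic methylene carbon).

Step 1
Reactants: 1 3-acetyl-3-methyloxolan-2-one (racemic)
Product: 2 5-chloro-3-methylpentan-2-one (racemic)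
Conditions: conc. HCl, H2O, 100 °C, product distilled out
Reagents that add atoms: hydrogen chloride, Cl
Why: Acid-mediated opening of the lactone by chloride at the O–CH2 carbon followed by decarboxylation of the β-keto acid (decarboxylative lactone cleavage) should give the γ-chloro ketone.

Step 2
Reactants: 2 5-chloro-3-methylpentan-2-one
Product: 3 2-(4-chlorobutan-2-yl)-2-methyl-1,3-dioxolane (racemic)
Conditions: ethane-1,2-diol, TsOH (cat.), toluene, reflux, Dean–Stark trap
Reagents that add atoms: ethane-1,2-diol, OCCO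
Why: Acid-catalysed ketalisation with azeotropic removal of water masks the ketone so that an organomagnesium reagent can be made from the chloride.

Step 3
Reactants: 3 2-(4-chlorobutan-2-yl)-2-methyl-1,3-dioxolane; 4 4,4-dimethylcyclohex-2-en-1-one
Product: 7 (3R)-4,4-dimethyl-3-[3-(2-methyl-1,3-dioxolan-2-yl)butyl]cyclohexan-1-one (epimers at the side-chain methine), via Grignard reagent 5 (not isolated), via dialkylzinc 6 (not isolated)
Conditions: Mg, THF, 50 °C; Zn(OMe)2 (0.5 equiv), Et2O, 25 °C, filtration; then 4, Cu(OTf)2 (2 mol %), (S,R,R)-phosphoramidite from 1,1'-bi-2-naphthol and bis(1-phenylethyl)amine (4 mol %), toluene, −30 °C; aq. NH4Cl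
Reagents that add atoms: none
Why: Copper-catalysed asymmetric conjugate addition of a dialkylzinc to a cyclic enone (4,4-disubstituted cyclohexenones are standard substrates) should set the ring stereocentre under ligand control, while the remote side-chain methine stays epimeric and is corrected in step 4.

Step 4
Reactants: 7 (3R)-4,4-dimethyl-3-[3-(2-methyl-1,3-dioxolan-2-yl)butyl]cyclohexan-1-one
Product: 9 (4aS,7S)-4,4,7,8-tetramethyl-3,4,4a,5,6,7-hexahydronaphthalen-1(2H)-one, via diketone 8 (not isolated)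
Conditions: 2 M HCl, THF, 25 °C; then KOH, MeOH, 65 °C; chromatography
Reagents that add atoms: none
Why: Ketal hydrolysis followed by intramolecular aldol condensation of the 1,7-diketone should give the conjugated tetrasubstituted enone as the thermodynamic sink, and equilibration of the γ-methine through the extended dienolate should favour the pseudoaxial 7-methyl group, trans to H-4a, which avoids A1,2 strain with the 8-methyl group.

Step 5
Reactants: 9 (4aS,7S)-4,4,7,8-tetramethyl-3,4,4a,5,6,7-hexahydronaphthalen-1(2H)-one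
Product: 10 (1S,4aS,7S)-4,4,7,8-tetramethyl-1,2,3,4,4a,5,6,7-octahydronaphthalen-1-ol
Conditions: (R)-2-methyl-CBS-oxazaborolidine (20 mol %), catecholborane, toluene, −78 °C
Reagents that add atoms: none
Why: CBS reduction of the enone, with the alkenyl arm as the large substituent, should deliver hydride under reagent control and give the (1S)-allylic alcohol whose C–O bond lies on the same face as H-4a.

Step 6
Reactants: 10 (1S,4aS,7S)-4,4,7,8-tetramethyl-1,2,3,4,4a,5,6,7-octahydronaphthalen-1-ol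
Product: 12 2-[(1R,2S,4aS)-1,2,5,5-tetramethyl-1,2,3,4,4a,5,6,7-octahydronaphthalen-1-yl]-N,N-dimethylacetamide, via ketene N,O-acetal 11 (not isolated)
Conditions: MeC(OMe)2NMe2 (5 equiv), xylene, 140 °C
Reagents that add atoms: N,N-dimethylacetamide dimethyl acetal, CC(OC)(OC)N(C)C
Why: Eschenmoser–Claisen rearrangement: the [3,3] shift of 11 is suprafacial, so the new quaternary carbon receives the CH2C(O)NMe2 group on the face of the former C–O bond (anti to the neighbouring methyl group) and the double bond moves to the ring-fusion carbon.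

Step 7
Reactants: 12 2-[(1R,2S,4aS)-1,2,5,5-tetramethyl-1,2,3,4,4a,5,6,7-octahydronaphthalen-1-yl]-N,N-dimethylacetamide
Product: 13 2-[(1R,2S,4aS)-1,2,5,5-tetramethyl-1,2,3,4,4a,5,6,7-octahydronaphthalen-1-yl]ethan-1-ol
Conditions: LiEt3BH (2.5 equiv), THF, 0 → 25 °C; aq. NaOH
Reagents that add atoms: none
Why: Reduction of the tertiary amide to the primary alcohol by a trialkylborohydride (C–N cleavage of the intermediate hemiaminal) should leave the hindered trisubstituted alkene untouched.

Step 8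
Reactants: 13 2-[(1R,2S,4aS)-1,2,5,5-tetramethyl-1,2,3,4,4a,5,6,7-octahydronaphthalen-1-yl]ethan-1-ol
Product: 14 2-[(1R,2S,4aS)-1,2,5,5-tetramethyl-1,2,3,4,4a,5,6,7-octahydronaphthalen-1-yl]ethyl trifluoromethanesulfonate
Conditions: Tf2O, 2,6-lutidine, CH2Cl2, −78 °C; cold filtration through silica, used at once
Reagents that add atoms: trifluoromethanesulfonic anhydride, O=S(=O)(OS(=O)(=O)C(F)(F)F)C(F)(F)F
Why: O-Triflation of the primary alcohol gives an electrophile reactive enough for C-alkylation of a hindered ketone enolate at low temperature.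

Step 9
Reactants: 15 2-(2-bromoethyl)-1,3-dioxolane; 16 2,3-dibromoprop-1-ene
Product: 18 2-(4-bromopent-4-en-1-yl)-1,3-dioxolane, via Grignard reagent 17 (not isolated)
Conditions: Mg, THF, 25 °C; then 16, CuI (5 mol %), THF, 0 → 25 °C
Reagents that add atoms: none
Why: Copper-catalysed allylic substitution of the allylic bromide by the Grignard reagent (SN2 and SN2' give the same product) leaves the less reactive alkenyl bromide in place.

Step 10
Reactants: 18 2-(4-bromopent-4-en-1-yl)-1,3-dioxolane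
Product: 19 5-bromohex-5-enal
Conditions: 1 M HCl, acetone–H2O, 40 °C
Reagents that add atoms: water, O
Why: Acid-catalysed acetal hydrolysis frees the aldehyde, the alkenyl bromide being inert to dilute acid.

Step 11
Reactants: 19 5-bromohex-5-enal; 20 1-(triphenyl-λ5-phosphanylidene)propan-2-one
Product: 21 (3E)-8-bromonona-3,8-dien-2-one
Conditions: CH2Cl2, 40 °C
Reagents that add atoms: none
Why: Wittig olefination with a stabilised ylide should give the (E)-enone.

Step 12
Reactants: 21 (3E)-8-bromonona-3,8-dien-2-one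
Product: 22 {[(3E)-8-bromonona-1,3,8-trien-2-yl]oxy}(tert-butyl)dimethylsilane
Conditions: TBSOTf, Et3N, CH2Cl2, 0 °C
Reagents that add atoms: tert-butyldimethylsilyl trifluoromethanesulfonate, CC(C)(C)[Si](C)(C)OS(=O)(=O)C(F)(F)F
Why: Soft enolisation of the methyl ketone (silyl triflate and amine) gives the 2-silyloxy-1,3-diene with the (E)-alkene unchanged.

Step 13
Reactants: 23 (2E)-but-2-enal
Product: 25 (2Z)-2-bromobut-2-enal, via 2,3-dibromobutanal 24 (not isolated)
Conditions: Br2, CH2Cl2, −20 °C; then Et3N, 0 → 25 °C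
Reagents that add atoms: bromine, BrBr
Why: Bromine addition and E2 loss of HBr from the α-position (α-bromination of an enal) should give the more stable (Z)-isomer, with bromine cis to the methyl group.

Step 14
Reactants: 25 (2Z)-2-bromobut-2-enal; 26 2-(chloromethyl)-1,4-dimethoxybenzene
Product: 28 (2E)-2-[(2,5-dimethoxyphenyl)methyl]but-2-enal, via benzylzinc chloride 27 (not isolated)
Conditions: Zn dust, LiCl, THF, 25 °C; then 25, Pd(PPh3)4 (3 mol %), THF, 25 °C
Reagents that add atoms: none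
Why: Negishi coupling of the benzylic zinc reagent with the alkenyl bromide proceeds with retention of alkene geometry, so the arylmethyl group ends up cis to the β-methyl group, and cross-coupling should outrun addition to the aldehyde.

Step 15
Reactants: 22 {[(3E)-8-bromonona-1,3,8-trien-2-yl]oxy}(tert-butyl)dimethylsilane; 28 (2E)-2-[(2,5-dimethoxyphenyl)methyl]but-2-enal
Product: 29 (1R,2S,6S)-2-(4-bromopent-4-en-1-yl)-4-[(tert-butyldimethylsilyl)oxy]-1-[(2,5-dimethoxyphenyl)methyl]-6-methylcyclohex-3-ene-1-carbaldehyde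
Conditions: (R)-B-o-tolyl oxazaborolidine from α,α-diphenylprolinol, activated with Tf2NH (20 mol %), CH2Cl2, −78 → −40 °C
Reagents that add atoms: none
Why: Lewis acid-catalysed Diels–Alder reaction in which the CH2 terminus of the 2-silyloxydiene bonds to the β-carbon of the enal (silyl enol ether para to the formyl-bearing carbon), the endo transition state places CHO cis to the bromopentenyl chain, the (E)-enal geometry places the 6-methyl group trans to CHO, and the chiral cationic oxazaborolidine selects the enal face.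

Step 16
Reactants: 29 (1R,2S,6S)-2-(4-bromopent-4-en-1-yl)-4-[(tert-butyldimethylsilyl)oxy]-1-[(2,5-dimethoxyphenyl)methyl]-6-methylcyclohex-3-ene-1-carbaldehyde
Product: 31 {[(3S,4S,5S)-3-(4-bromopent-4-en-1-yl)-4-[(2,5-dimethoxyphenyl)methyl]-4,5-dimethylcyclohex-1-en-1-yl]oxy}(tert-butyl)dimethylsilane, via tosylhydrazone 30 (not isolated)
Conditions: TsNHNH2, THF, 40 °C; then catecholborane, CHCl3, 0 °C; NaOAc·3H2O, 60 °C
Reagents that add atoms: none
Why: Reduction of the tosylhydrazone with catecholborane and loss of sulfinate and N2 (a mild variant of Wolff–Kishner deoxygenation) should turn the neopentyl aldehyde into the methyl group without touching the silyl enol ether, the alkenyl bromide or the three stereocentres.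

Step 17
Reactants: 31 {[(3S,4S,5S)-3-(4-bromopent-4-en-1-yl)-4-[(2,5-dimethoxyphenyl)methyl]-4,5-dimethylcyclohex-1-en-1-yl]oxy}(tert-butyl)dimethylsilane; 14 2-[(1R,2S,4aS)-1,2,5,5-tetramethyl-1,2,3,4,4a,5,6,7-octahydronaphthalen-1-yl]ethyl trifluoromethanesulfonate
Product: 33 (3S,4S,5S)-3-(4-bromopent-4-en-1-yl)-4-[(2,5-dimethoxyphenyl)methyl]-4,5-dimethyl-2-{2-[(1R,2S,4aS)-1,2,5,5-tetramethyl-1,2,3,4,4a,5,6,7-octahydronaphthalen-1-yl]ethyl}cyclohexan-1-one (both C2 epimers), via lithium enolate 32 (not isolated)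
Conditions: MeLi (1.1 equiv), DME, 0 → 25 °C; then 14, THF, −78 → −10 °C
Reagents that add atoms: none
Why: Regiospecific enolate formation from the silyl enol ether (Si–O cleavage by MeLi) and C-alkylation with the primary triflate join the two fragments at C5; the configuration of this new centre is immaterial because step 18 passes through the enolate again.

Step 18
Reactants: 33 (3S,4S,5S)-3-(4-bromopent-4-en-1-yl)-4-[(2,5-dimethoxyphenyl)methyl]-4,5-dimethyl-2-{2-[(1R,2S,4aS)-1,2,5,5-tetramethyl-1,2,3,4,4a,5,6,7-octahydronaphthalen-1-yl]ethyl}cyclohexan-1-one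
Product: 35 (3S,4S,4aR,8aS)-4-[(2,5-dimethoxyphenyl)methyl]-3,4-dimethyl-8-methylidene-8a-{2-[(1R,2S,4aS)-1,2,5,5-tetramethyl-1,2,3,4,4a,5,6,7-octahydronaphthalen-1-yl]ethyl}-3,4,4a,5,6,7,8,8a-octahydronaphthalen-1(2H)-one, via sodium enolate 34 (not isolated)
Conditions: Pd2(dba)3 (5 mol %), DPEphos (12 mol %), NaOtBu (1.5 equiv), THF, 65 °C
Reagents that add atoms: none
Why: Oxidative addition of zerovalent palladium into the C4–Br bond gives an alkenylpalladium bromide, NaOtBu equilibrates the two ketone enolates, and the enolate on C5 (34) binds palladium through carbon so that C–C reductive elimination from a seven-membered palladacycle forms the C4–C5 bond. The closest known reaction type is the palladium-catalysed intramolecular α-alkenylation of ketones used to annulate methylenecycloalkanes. Ring A closes in a 6-exo fashion with respect to the C5=C6 enolate double bond (enol-exo), the new bond forming perpendicular to the enolate plane. The new quaternary stereocentre C5 is controlled by C10: the three-carbon tether C1–C3 can reach only the enolate face syn to the C10–C1 bond, so the ring fusion must be cis, and both C5 epimers of 33 converge on one configuration through the planar enolate. The step needs regioselectivity between the two α-carbons, which the tether secures because the C7 enolate would have to close an eight-membered ring and simply re-equilibrates; it also needs C- over O-alkenylation and coupling faster than loss of HBr from the bromoalkene, for which the wide-bite-angle bisphosphine and the moderate temperature are chosen.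

Step 19
Reactants: 35 (3S,4S,4aR,8aS)-4-[(2,5-dimethoxyphenyl)methyl]-3,4-dimethyl-8-methylidene-8a-{2-[(1R,2S,4aS)-1,2,5,5-tetramethyl-1,2,3,4,4a,5,6,7-octahydronaphthalen-1-yl]ethyl}-3,4,4a,5,6,7,8,8a-octahydronaphthalen-1(2H)-one
Product: 37 2-{[(1S,2S,4aR,8aR)-1,2-dimethyl-5-methylidene-4a-{2-[(1R,2S,4aS)-1,2,5,5-tetramethyl-1,2,3,4,4a,5,6,7-octahydronaphthalen-1-yl]ethyl}decahydronaphthalen-1-yl]methyl}-1,4-dimethoxybenzene, via hydrazone 36 (not isolated)
Conditions: N2H4·H2O, KOH, diethylene glycol, 140 °C, then 200 °C with removal of water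
Reagents that add atoms: none
Why: Wolff–Kishner reduction deletes the temporary ketone through a diazenide anion and carbanion protonation (no carbon radical that could trigger a 1,2-vinyl shift of the neighbouring methylidene unit), and no stereocentre lies next to the carbonyl on its enolisable side.

Step 20
Reactants: 37 2-{[(1S,2S,4aR,8aR)-1,2-dimethyl-5-methylidene-4a-{2-[(1R,2S,4aS)-1,2,5,5-tetramethyl-1,2,3,4,4a,5,6,7-octahydronaphthalen-1-yl]ethyl}decahydronaphthalen-1-yl]methyl}-1,4-dimethoxybenzene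
Product: 38 2-{[(1S,2S,4aR,8aR)-1,2-dimethyl-5-methylidene-4a-{2-[(1R,2S,4aS)-1,2,5,5-tetramethyl-1,2,3,4,4a,5,6,7-octahydronaphthalen-1-yl]ethyl}decahydronaphthalen-1-yl]methyl}benzene-1,4-diol
Conditions: n-BuSH, n-BuLi, HMPA, 0 °C; then 37, 105 °C; dilute HCl, under Ar
Reagents that add atoms: none
Why: SN2 demethylation of both aryl methyl ethers by thiolate under non-acidic conditions should free the hydroquinone without isomerising the 1,1-disubstituted or the trisubstituted alkene.

Step 21
Reactants: 38 2-{[(1S,2S,4aR,8aR)-1,2-dimethyl-5-methylidene-4a-{2-[(1R,2S,4aS)-1,2,5,5-tetramethyl-1,2,3,4,4a,5,6,7-octahydronaphthalen-1-yl]ethyl}decahydronaphthalen-1-yl]methyl}benzene-1,4-diol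
Product: 39 2-{[(1S,2S,4aR,8aR)-1,2-dimethyl-5-methylidene-4a-{2-[(1R,2S,4aS)-1,2,5,5-tetramethyl-1,2,3,4,4a,5,6,7-octahydronaphthalen-1-yl]ethyl}decahydronaphthalen-1-yl]methyl}-1,4-phenylene bis(hydrogen sulfate) (CNP0439949.2)
Conditions: SO3·pyridine (6 equiv), pyridine, 50 °C; then cation-exchange resin (H+ form), 0 °C
Reagents that add atoms: sulfur trioxide–pyridine complex, O=S(=O)([O-])[n+]1ccccc1
Why: O-Sulfation of both phenols with the sulfur trioxide–amine complex and protonation of the bis-sulfate salt should give the target, the alkenes being inert to this mild sulfating agent.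

Compound list

1 | 3-acetyl-3-methyloxolan-2-one (racemic) | CC(=O)C1(C)CCOC1=O | starting material
2 | 5-chloro-3-methylpentan-2-one (racemic) | CC(=O)C(C)CCCl | intermediate
3 | 2-(4-chlorobutan-2-yl)-2-methyl-1,3-dioxolane (racemic) | CC(CCCl)C1(C)OCCO1 | intermediate
4 | 4,4-dimethylcyclohex-2-en-1-one | CC1(C)CCC(=O)C=C1 | starting material
5 | [3-(2-methyl-1,3-dioxolan-2-yl)butyl]magnesium chloride | CC(CC[Mg]Cl)C1(C)OCCO1 | intermediate (not isolated)
6 | bis[3-(2-methyl-1,3-dioxolan-2-yl)butyl]zinc | CC(CC[Zn]CCC(C)C1(C)OCCO1)C1(C)OCCO1 | intermediate (not isolated)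
7 | (3R)-4,4-dimethyl-3-[3-(2-methyl-1,3-dioxolan-2-yl)butyl]cyclohexan-1-one (epimers at the side-chain methine) | O=C1CCC(C)(C)[C@H](CCC(C)C2(C)OCCO2)C1 | intermediate
8 | (3R)-4,4-dimethyl-3-(3-methyl-4-oxopentyl)cyclohexan-1-one (epimers at the side-chain methine) | O=C1CCC(C)(C)[C@H](CCC(C)C(C)=O)C1 | intermediate (not isolated)
9 | (4aS,7S)-4,4,7,8-tetramethyl-3,4,4a,5,6,7-hexahydronaphthalen-1(2H)-one (H-4a and 7-CH3 trans) | O=C1CCC(C)(C)[C@@H]2CC[C@H](C)C(C)=C12 | intermediate
10 | (1S,4aS,7S)-4,4,7,8-tetramethyl-1,2,3,4,4a,5,6,7-octahydronaphthalen-1-ol (OH cis to H-4a) | O[C@H]1CCC(C)(C)[C@@H]2CC[C@H](C)C(C)=C12 | intermediate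
11 | N,N-dimethyl-1-{[(1S,4aS,7S)-4,4,7,8-tetramethyl-1,2,3,4,4a,5,6,7-octahydronaphthalen-1-yl]oxy}ethen-1-amine | C=C(N(C)C)O[C@H]1CCC(C)(C)[C@@H]2CC[C@H](C)C(C)=C12 | intermediate (not isolated)
12 | 2-[(1R,2S,4aS)-1,2,5,5-tetramethyl-1,2,3,4,4a,5,6,7-octahydronaphthalen-1-yl]-N,N-dimethylacetamide | CN(C)C(=O)C[C@@]1(C)C2=CCCC(C)(C)[C@@H]2CC[C@@H]1C | intermediate
13 | 2-[(1R,2S,4aS)-1,2,5,5-tetramethyl-1,2,3,4,4a,5,6,7-octahydronaphthalen-1-yl]ethan-1-ol | OCC[C@@]1(C)C2=CCCC(C)(C)[C@@H]2CC[C@@H]1C | intermediate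
14 | 2-[(1R,2S,4aS)-1,2,5,5-tetramethyl-1,2,3,4,4a,5,6,7-octahydronaphthalen-1-yl]ethyl trifluoromethanesulfonate | O=S(=O)(OCC[C@@]1(C)C2=CCCC(C)(C)[C@@H]2CC[C@@H]1C)C(F)(F)F | intermediate
15 | 2-(2-bromoethyl)-1,3-dioxolane | BrCCC1OCCO1 | starting material
16 | 2,3-dibromoprop-1-ene | C=C(Br)CBr | starting material
17 | [2-(1,3-dioxolan-2-yl)ethyl]magnesium bromide | Br[Mg]CCC1OCCO1 | intermediate (not isolated)
18 | 2-(4-bromopent-4-en-1-yl)-1,3-dioxolane | C=C(Br)CCCC1OCCO1 | intermediate
19 | 5-bromohex-5-enal | C=C(Br)CCCC=O | intermediate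
20 | 1-(triphenyl-λ5-phosphanylidene)propan-2-one | CC(=O)C=P(c1ccccc1)(c1ccccc1)c1ccccc1 | starting material
21 | (3E)-8-bromonona-3,8-dien-2-one | CC(=O)/C=C/CCCC(Br)=C | intermediate
22 | {[(3E)-8-bromonona-1,3,8-trien-2-yl]oxy}(tert-butyl)dimethylsilane | C=C(O[Si](C)(C)C(C)(C)C)/C=C/CCCC(Br)=C | intermediate
23 | (2E)-but-2-enal | C/C=C/C=O | starting material
24 | 2,3-dibromobutanal | CC(Br)C(Br)C=O | intermediate (not isolated)
25 | (2Z)-2-bromobut-2-enal | C/C=C(\Br)C=O | intermediate
26 | 2-(chloromethyl)-1,4-dimethoxybenzene | COc1ccc(OC)c(CCl)c1 | starting material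
27 | [(2,5-dimethoxyphenyl)methyl]zinc chloride | COc1ccc(OC)c(C[Zn]Cl)c1 | intermediate (not isolated)
28 | (2E)-2-[(2,5-dimethoxyphenyl)methyl]but-2-enal (arylmethyl cis to the β-methyl) | C/C=C(\Cc1cc(OC)ccc1OC)C=O | intermediate
29 | (1R,2S,6S)-2-(4-bromopent-4-en-1-yl)-4-[(tert-butyldimethylsilyl)oxy]-1-[(2,5-dimethoxyphenyl)methyl]-6-methylcyclohex-3-ene-1-carbaldehyde (CHO cis to the C2 chain, trans to 6-CH3) | C=C(Br)CCC[C@H]1C=C(O[Si](C)(C)C(C)(C)C)C[C@H](C)[C@]1(C=O)Cc1cc(OC)ccc1OC | intermediate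
30 | (E)-4-methylbenzenesulfonylhydrazone of 29 | C=C(Br)CCC[C@H]1C=C(O[Si](C)(C)C(C)(C)C)C[C@H](C)[C@]1(/C=N/NS(=O)(=O)c1ccc(C)cc1)Cc1cc(OC)ccc1OC | intermediate (not isolated)
31 | {[(3S,4S,5S)-3-(4-bromopent-4-en-1-yl)-4-[(2,5-dimethoxyphenyl)methyl]-4,5-dimethylcyclohex-1-en-1-yl]oxy}(tert-butyl)dimethylsilane | C=C(Br)CCC[C@H]1C=C(O[Si](C)(C)C(C)(C)C)C[C@H](C)[C@]1(C)Cc1cc(OC)ccc1OC | intermediate
32 | lithium (3S,4S,5S)-3-(4-bromopent-4-en-1-yl)-4-[(2,5-dimethoxyphenyl)methyl]-4,5-dimethylcyclohex-1-en-1-olate | C=C(Br)CCC[C@H]1C=C(O[Li])C[C@H](C)[C@]1(C)Cc1cc(OC)ccc1OC | intermediate (not isolated)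
33 | (3S,4S,5S)-3-(4-bromopent-4-en-1-yl)-4-[(2,5-dimethoxyphenyl)methyl]-4,5-dimethyl-2-{2-[(1R,2S,4aS)-1,2,5,5-tetramethyl-1,2,3,4,4a,5,6,7-octahydronaphthalen-1-yl]ethyl}cyclohexan-1-one (both C2 epimers) | O=C1C[C@H](C)[C@](C)(Cc2cc(OC)ccc2OC)[C@@H](CCCC(Br)=C)C1CC[C@@]1(C)C2=CCCC(C)(C)[C@@H]2CC[C@@H]1C | intermediate
34 | sodium enolate of 33 on the carbon bearing the ethyl link (cyclohex-1-en-1-olate) | [Na]OC=1C[C@H](C)[C@](C)(Cc2cc(OC)ccc2OC)[C@@H](CCCC(Br)=C)C=1CC[C@@]1(C)C2=CCCC(C)(C)[C@@H]2CC[C@@H]1C | intermediate (not isolated)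
35 | (3S,4S,4aR,8aS)-4-[(2,5-dimethoxyphenyl)methyl]-3,4-dimethyl-8-methylidene-8a-{2-[(1R,2S,4aS)-1,2,5,5-tetramethyl-1,2,3,4,4a,5,6,7-octahydronaphthalen-1-yl]ethyl}-3,4,4a,5,6,7,8,8a-octahydronaphthalen-1(2H)-one (cis-fused) | C=C1CCC[C@H]2[C@]1(CC[C@@]1(C)C3=CCCC(C)(C)[C@@H]3CC[C@@H]1C)C(=O)C[C@H](C)[C@]2(C)Cc1cc(OC)ccc1OC | intermediate
36 | hydrazone of 35 (E/Z mixture) | C=C1CCC[C@H]2[C@]1(CC[C@@]1(C)C3=CCCC(C)(C)[C@@H]3CC[C@@H]1C)C(=NN)C[C@H](C)[C@]2(C)Cc1cc(OC)ccc1OC | intermediate (not isolated)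
37 | 2-{[(1S,2S,4aR,8aR)-1,2-dimethyl-5-methylidene-4a-{2-[(1R,2S,4aS)-1,2,5,5-tetramethyl-1,2,3,4,4a,5,6,7-octahydronaphthalen-1-yl]ethyl}decahydronaphthalen-1-yl]methyl}-1,4-dimethoxybenzene | C=C1CCC[C@H]2[C@]1(CC[C@@]1(C)C3=CCCC(C)(C)[C@@H]3CC[C@@H]1C)CC[C@H](C)[C@]2(C)Cc1cc(OC)ccc1OC | intermediate
38 | 2-{[(1S,2S,4aR,8aR)-1,2-dimethyl-5-methylidene-4a-{2-[(1R,2S,4aS)-1,2,5,5-tetramethyl-1,2,3,4,4a,5,6,7-octahydronaphthalen-1-yl]ethyl}decahydronaphthalen-1-yl]methyl}benzene-1,4-diol | C=C1CCC[C@H]2[C@]1(CC[C@@]1(C)C3=CCCC(C)(C)[C@@H]3CC[C@@H]1C)CC[C@H](C)[C@]2(C)Cc1cc(O)ccc1O | intermediate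
39 | 2-{[(1S,2S,4aR,8aR)-1,2-dimethyl-5-methylidene-4a-{2-[(1R,2S,4aS)-1,2,5,5-tetramethyl-1,2,3,4,4a,5,6,7-octahydronaphthalen-1-yl]ethyl}decahydronaphthalen-1-yl]methyl}-1,4-phenylene bis(hydrogen sulfate) (CNP0439949.2) | C=C1CCC[C@H]2[C@]1(CC[C@@]1(C)C3=CCCC(C)(C)[C@@H]3CC[C@@H]1C)CC[C@H](C)[C@]2(C)Cc1cc(OS(=O)(=O)O)ccc1OS(=O)(=O)O | target

Total step count: 21. Longest linear sequence: 13 steps (steps 1–8, then 17–21).

Steps most likely to fail

1. Step 18 (ring closure). Reductive elimination at the crowded, fully substituted enolate carbon may be slower than base-induced loss of HBr from the bromoalkene or protodebromination, so that ring A does not close. The fallback replaces cross-coupling by π-acid activation of an alkyne. Setting out from 33, TBAF in DMF at 60 °C removes HBr from the 2-bromoalkene to give the alkynyl ketone F1. TBSOTf and Et3N under equilibrating conditions then give the tetrasubstituted silyl enol ether F2; the regioisomeric enol ether cannot cyclise and is recycled through F1. A cationic gold catalyst from (Ph3P)AuCl and AgBF4 in CH2Cl2–MeOH should then effect a Conia-ene-type 6-exo-dig carbocyclisation, again on the face syn to the side-chain methine, and the route is rejoined at 35.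

2. Step 17 (fragment union). Proton transfer between enolate and product (loss of regiocontrol, double alkylation), O-alkylation, or ionisation and π-cyclisation of the triflate before C-alkylation may erode the coupling. The fallback forms the same C–C bond by carbonyl addition. Setting out from 13 and 31, oxidation of 13 with DMP (triacetoxy periodinane) gives the aldehyde F3. BF3·OEt2-mediated Mukaiyama aldol addition of 31 to F3 at −78 °C gives the hydroxy ketone F4, and MsCl/Et3N followed by DBU gives the enone F5. Conjugate reduction with [(Ph3P)CuH]6 then returns to the route at 33.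

3. Step 15 (cycloaddition). Enantiofacial discrimination of the trisubstituted enal by the chiral Lewis acid may be insufficient, or turnover too slow at the low temperature needed for selectivity. The fallback takes absolute control from the enantiopure partner instead of the catalyst. Setting out from 22 and 28, the cycloaddition is run with Me2AlCl in CH2Cl2 at −78 °C, which should give 29 together with its enantiomer F6 (same endo and regiochemical outcome). Step 16 converts the pair, through tosylhydrazone F7, into 31 and its enantiomer F8. Alkylation of the racemic enolate (32 and its enantiomer, lithium enolate F9) with enantiopure 14 gives 33 and the diastereomeric ketone F10, which is removed by chromatography (at the latest after ring closure), rejoining the route at 33.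

Further compounds

F1 | step 18 | (3S,4S,5S)-4-[(2,5-dimethoxyphenyl)methyl]-4,5-dimethyl-3-(pent-4-yn-1-yl)-2-{2-[(1R,2S,4aS)-1,2,5,5-tetramethyl-1,2,3,4,4a,5,6,7-octahydronaphthalen-1-yl]ethyl}cyclohexan-1-one | O=C1C[C@H](C)[C@](C)(Cc2cc(OC)ccc2OC)[C@@H](CCCC#C)C1CC[C@@]1(C)C2=CCCC(C)(C)[C@@H]2CC[C@@H]1C
F2 | step 18 | tetrasubstituted tert-butyldimethylsilyl enol ether of F1 | CC(C)(C)[Si](C)(C)OC=1C[C@H](C)[C@](C)(Cc2cc(OC)ccc2OC)[C@@H](CCCC#C)C=1CC[C@@]1(C)C2=CCCC(C)(C)[C@@H]2CC[C@@H]1C
F3 | step 17 | 2-[(1R,2S,4aS)-1,2,5,5-tetramethyl-1,2,3,4,4a,5,6,7-octahydronaphthalen-1-yl]acetaldehyde | O=CC[C@@]1(C)C2=CCCC(C)(C)[C@@H]2CC[C@@H]1C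
F4 | step 17 | β-hydroxy ketone from 31 and F3 (epimers at the two new centres) | O=C1C[C@H](C)[C@](C)(Cc2cc(OC)ccc2OC)[C@@H](CCCC(Br)=C)C1C(O)C[C@@]1(C)C2=CCCC(C)(C)[C@@H]2CC[C@@H]1C
F5 | step 17 | 2-alkylidene ketone from F4 (E/Z mixture) | O=C1C[C@H](C)[C@](C)(Cc2cc(OC)ccc2OC)[C@@H](CCCC(Br)=C)C1=CC[C@@]1(C)C2=CCCC(C)(C)[C@@H]2CC[C@@H]1C
F6 | step 15 | enantiomer of 29, (1S,2R,6R) | C=C(Br)CCC[C@@H]1C=C(O[Si](C)(C)C(C)(C)C)C[C@@H](C)[C@@]1(C=O)Cc1cc(OC)ccc1OC
F7 | step 15 | enantiomer of tosylhydrazone 30 | C=C(Br)CCC[C@@H]1C=C(O[Si](C)(C)C(C)(C)C)C[C@@H](C)[C@@]1(/C=N/NS(=O)(=O)c1ccc(C)cc1)Cc1cc(OC)ccc1OC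
F8 | step 15 | enantiomer of 31, (3R,4R,5R) | C=C(Br)CCC[C@@H]1C=C(O[Si](C)(C)C(C)(C)C)C[C@@H](C)[C@@]1(C)Cc1cc(OC)ccc1OC
F9 | step 15 | enantiomer of lithium enolate 32 | C=C(Br)CCC[C@@H]1C=C(O[Li])C[C@@H](C)[C@@]1(C)Cc1cc(OC)ccc1OC
F10 | step 15 | diastereomer of 33 with the (3R,4R,5R)-cyclohexanone unit | O=C1C[C@@H](C)[C@@](C)(Cc2cc(OC)ccc2OC)[C@H](CCCC(Br)=C)C1CC[C@@]1(C)C2=CCCC(C)(C)[C@@H]2CC[C@@H]1C
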